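**Strategy.** Going round the central 1,4-benzoquinone ring, the triad C(aryl)–C(O)–C(=O) occurs twice (C3–C2–C1 and C6–C5–C4). Each triad already has the connectivity and oxidation state of an arylpyruvyl residue. The plan therefore cuts the ring bonds C3–C4 and C6–C1, which join the two triads. In the forward direction, two molecules of an O-silylated S-phenyl 3-(4-hydroxyphenyl)-2-oxopropanethioate are soft-enolised on magnesium and acylate one another head to tail. This twofold Claisen condensation makes both bonds, closes the carbocycle and gives the 2,5-dihydroxyquinone with no redox adjustment. Double O-acylation with a Sharpless-derived (2Z,4S,5S)-epoxyhexenoyl chloride and desilylation finish the synthesis.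

Key step: step 4

**Remarks on the chemistry**
- The target is read as the 2,5-bis-O-[(2Z,4S,5S)-4,5-epoxyhex-2-enoyl] derivative of atromentin. Both epoxides are trans and both side chains are identical.
- Formula check: two oxo thioester molecules minus two thiol molecules equal the dihydroxyquinone. The key step is therefore redox-neutral.
- The thioester is S-phenyl and not S-alkyl. Stabilised magnesium enolates are known to be C-acylated only by activated acyl donors. The arenethiolate is the better leaving group by about four pKa units, and it also raises the C–H acidity, which helps complete enolisation.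
- The 2-oxo group is unveiled last, from a 2-hydroxy thioester.
  - 4-Hydroxyphenylpyruvic acid is mainly an enol in aprotic solvents, so silylation would also cap the enol oxygen, which cannot be freed selectively beside an aryl silyl ether.
  - Carbodiimide activation of the enolisable oxo acid would also invite self-condensation.
- E-enriched commercial crotyl alcohol is assumed. Material from residual Z isomer is removed by chromatography at the methyl ester stage.

**Step 1**
Reactants: 1 (±)-2-hydroxy-3-(4-hydroxyphenyl)propanoic acid; 2 tert-butyldimethylsilyl chloride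
Product: 4 (±)-2-hydroxy-3-[4-(tert-butyldimethylsilyloxy)phenyl]propanoic acid, via bis-silyl derivative 3 (not isolated)
Conditions: 2 (2.1 equiv), imidazole, DMF, 0 °C to rt; then AcOH/THF/H2O, rt
Reagents that add atoms: 2 tert-butyldimethylsilyl chloride, C[Si](C)(Cl)C(C)(C)C
Why: Imidazole-promoted silylation should take the carboxyl and phenol oxygens well before the hindered, electron-poor secondary hydroxyl when only two equivalents of 2 are offered, and dilute acetic acid then hydrolyses the labile silyl ester but not the aryl silyl ether; the racemic carbinol centre is irrelevant because step 3 erases it.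

**Step 2**
Reactants: 4 (±)-2-hydroxy-3-[4-(tert-butyldimethylsilyloxy)phenyl]propanoic acid; 5 thiophenol
Product: 6 (±)-S-phenyl 2-hydroxy-3-[4-(tert-butyldimethylsilyloxy)phenyl]propanethioate
Conditions: 5, DCC, HOBt (cat.), CH2Cl2, 0 °C to rt
Reagents that add atoms: 5 thiophenol, Sc1ccccc1
Why: In this carbodiimide thioesterification the soft, strongly nucleophilic thiol should outrun the free secondary hydroxyl, and no acyl-transfer base is present that could promote O-acylation.

**Step 3**
Reactants: 6 (±)-S-phenyl 2-hydroxy-3-[4-(tert-butyldimethylsilyloxy)phenyl]propanethioate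
Product: 7 S-phenyl 3-[4-(tert-butyldimethylsilyloxy)phenyl]-2-oxopropanethioate
Conditions: Dess–Martin periodinane (1.1 equiv), CH2Cl2, 0 °C to rt; filtration through silica, used at once
Reagents that add atoms: none
Why: The Dess–Martin oxidation of a 2-hydroxy (thio)ester to the 2-oxo (thio)ester is base-free and slightly acidic, so the enolisable, aldol-prone product never meets base, and thioester sulfur and aryl silyl ether are inert to the periodinane.

**Step 4**
Reactants: 7 S-phenyl 3-[4-(tert-butyldimethylsilyloxy)phenyl]-2-oxopropanethioate (two molecules)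
Product: 10 2,5-dihydroxy-3,6-bis[4-(tert-butyldimethylsilyloxy)phenyl]-1,4-benzoquinone, via open-chain Claisen dimer 8 (not isolated), via cyclohexanetetraone tautomer 9 (not isolated)
Conditions: slow addition of 7 to MgBr2·OEt2 (2.5 equiv), iPr2NEt (4 equiv), degassed CH2Cl2, −20 °C, then rt to 40 °C, Ar; cold 1 M HCl
Reagents that add atoms: none
Why: Proposed new method: MgBr2 binds the 1,2-dioxygen unit of 7 in a five-membered chelate, iPr2NEt removes a benzylic proton, and the benzylic carbon of one chelated enolate adds to the magnesium-activated thioester carbonyl of a second one, so that loss of thiophenolate gives 8, in which the same donor (ArCH2) and acceptor (COSPh) now stand six atoms apart. Ring closure is a Dieckmann-type 6-(enolendo)-exo-trig acylation to tetraone 9, the keto tautomer of 10, and twofold deprotonation to the magnesium salt of the vinylogous diacid takes the product out of every equilibrium. The closest known reaction types are the MgBr2·OEt2/iPr2NEt soft-enolisation acylation of ketones and thioesters by activated acyl donors and the Dieckmann condensation, whereas a twofold head-to-tail version on a 2-oxo thioester has not been shown. No stereocentre is formed. The step needs C-acylation at the thioester to beat aldol addition to the 2-oxo group (with ensuing lactonisation) and chain growth: inverse addition into excess MgBr2 and base enolises each molecule on arrival so that no free ketone is offered, the S-phenyl group makes the thioester a competent and the only acceptor, O-acylation is reversed by thiophenolate, and closure of 8 is intramolecular. The excess of MgBr2 lets each 1,2-dioxygen pair of 8 hold its own magnesium, the binding mode of the product, instead of a 1,3-diketonate chelate that would keep the chain extended.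

**Step 5**
Reactants: 11 (E)-but-2-en-1-ol
Product: 12 (2S,3S)-2,3-epoxybutan-1-ol
Conditions: Ti(OiPr)4 (cat.), L-(+)-diisopropyl tartrate (cat.), tBuOOH (anhydrous, in decane), 4 Å MS, CH2Cl2, −20 °C; P(OMe)3; non-aqueous work-up, distillation
Reagents that add atoms: tert-butyl hydroperoxide, CC(C)(C)OO
Why: In the Katsuki–Sharpless asymmetric epoxidation the L-(+)-tartrate complex delivers oxygen to the face of the E-allylic alcohol that gives the (2S,3S)-epoxide, which sets both stereocentres of the side chain (later C4 and C5), the trans relationship following from the E-alkene.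

**Step 6**
Reactants: 12 (2S,3S)-2,3-epoxybutan-1-ol; 13 methyl bis(2,2,2-trifluoroethyl)phosphonoacetate
Product: 15 methyl (2Z,4S,5S)-4,5-epoxyhex-2-enoate, via epoxy aldehyde 14 (not isolated)
Conditions: IBX, EtOAc, 75 °C; filter, dry (4 Å MS); filtrate added to 13 (1.1 equiv), KN(SiMe3)2 (1.05 equiv), 18-crown-6, THF, −78 °C
Reagents that add atoms: 13 methyl bis(2,2,2-trifluoroethyl)phosphonoacetate, COC(=O)CP(=O)(OCC(F)(F)F)OCC(F)(F)F
Why: IBX oxidation gives the configurationally stable, volatile epoxy aldehyde as a salt-free filtrate that need not be isolated, and the Still–Gennari variant of the Horner–Wadsworth–Emmons olefination (electron-poor phosphonate, dissociated potassium ion) eliminates under kinetic control to the Z-enoate without touching C4 or C5.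

**Step 7**
Reactants: 15 methyl (2Z,4S,5S)-4,5-epoxyhex-2-enoate
Product: 16 potassium (2Z,4S,5S)-4,5-epoxyhex-2-enoate
Conditions: KOSiMe3 (1.0 equiv), Et2O, 0 °C to rt; salt filtered off under Ar
Reagents that add atoms: potassium trimethylsilanolate, C[Si](C)(C)[O-].[K+]
Why: Anhydrous silanolate cleavage of the methyl ester delivers the carboxylate as a salt that precipitates from ether, so the free Z-epoxy acid, which lactonises onto its epoxide under acid, is never formed.

**Step 8**
Reactants: 16 potassium (2Z,4S,5S)-4,5-epoxyhex-2-enoate (2.5 equiv); 10 2,5-dihydroxy-3,6-bis[4-(tert-butyldimethylsilyloxy)phenyl]-1,4-benzoquinone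
Product: 18 2,5-bis[4-(tert-butyldimethylsilyloxy)phenyl]-3,6-dioxocyclohexa-1,4-diene-1,4-diyl bis[(2Z,4S,5S)-4,5-epoxyhex-2-enoate], via acid chloride 17 (not isolated)
Conditions: 16, (COCl)2 (0.95 equiv per 16), Et2O, 0 °C; supernatant added to 10, iPr2NEt (2.0 equiv), CH2Cl2, −40 to 0 °C
Reagents that add atoms: oxalyl chloride, O=C(Cl)C(=O)Cl (supplies the chlorine of 17; none of its atoms remains in 18)
Why: A dry potassium carboxylate and oxalyl chloride give the acid chloride without HCl, the classical isomerisation-free access to Z-enoyl chlorides such as angeloyl chloride, and the preformed bis(ammonium) salt of the vinylogous diacid 10 is O-acylated like any hydroxyquinone with no free amine left to form a vinylketene or to isomerise the alkene, the para-quinone diester being the more stable O-acyl isomer.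

**Step 9**
Reactants: 18 2,5-bis[4-(tert-butyldimethylsilyloxy)phenyl]-3,6-dioxocyclohexa-1,4-diene-1,4-diyl bis[(2Z,4S,5S)-4,5-epoxyhex-2-enoate]
Product: 19 2,5-bis(4-hydroxyphenyl)-3,6-dioxocyclohexa-1,4-diene-1,4-diyl bis[(2Z,4S,5S)-4,5-epoxyhex-2-enoate] (CNP0407724.1)
Conditions: Et3N·3HF, THF, 0 °C to rt; pH 6 buffer work-up
Reagents that add atoms: none
Why: Fluoride cleavage of the aryl silyl ethers is driven by the Si–F bond, and the weakly acidic, poorly nucleophilic Et3N·3HF releases the phenols in protonated form, which should prevent acyl transfer from the activated enol esters, while it opens epoxides only at much higher temperature.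

**Compound list**
1 | (±)-2-hydroxy-3-(4-hydroxyphenyl)propanoic acid (DL-4-hydroxyphenyllactic acid) | O=C(O)C(O)Cc1ccc(O)cc1 | starting material
2 | tert-butyldimethylsilyl chloride | C[Si](C)(Cl)C(C)(C)C | starting material
3 | tert-butyldimethylsilyl (±)-2-hydroxy-3-[4-(tert-butyldimethylsilyloxy)phenyl]propanoate | CC(C)(C)[Si](C)(C)OC(=O)C(O)Cc1ccc(O[Si](C)(C)C(C)(C)C)cc1 | intermediate
4 | (±)-2-hydroxy-3-[4-(tert-butyldimethylsilyloxy)phenyl]propanoic acid | OC(=O)C(O)Cc1ccc(O[Si](C)(C)C(C)(C)C)cc1 | intermediate
5 | thiophenol | Sc1ccccc1 | starting material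
6 | (±)-S-phenyl 2-hydroxy-3-[4-(tert-butyldimethylsilyloxy)phenyl]propanethioate | O=C(Sc1ccccc1)C(O)Cc1ccc(O[Si](C)(C)C(C)(C)C)cc1 | intermediate
7 | S-phenyl 3-[4-(tert-butyldimethylsilyloxy)phenyl]-2-oxopropanethioate | O=C(Sc1ccccc1)C(=O)Cc1ccc(O[Si](C)(C)C(C)(C)C)cc1 | intermediate
8 | S-phenyl 3,6-bis[4-(tert-butyldimethylsilyloxy)phenyl]-2,4,5-trioxohexanethioate | O=C(Sc1ccccc1)C(=O)C(c1ccc(O[Si](C)(C)C(C)(C)C)cc1)C(=O)C(=O)Cc1ccc(O[Si](C)(C)C(C)(C)C)cc1 | intermediate
9 | 3,6-bis[4-(tert-butyldimethylsilyloxy)phenyl]cyclohexane-1,2,4,5-tetraone | O=C1C(=O)C(c2ccc(O[Si](C)(C)C(C)(C)C)cc2)C(=O)C(=O)C1c1ccc(O[Si](C)(C)C(C)(C)C)cc1 | intermediate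
10 | 2,5-dihydroxy-3,6-bis[4-(tert-butyldimethylsilyloxy)phenyl]-1,4-benzoquinone | O=C1C(O)=C(c2ccc(O[Si](C)(C)C(C)(C)C)cc2)C(=O)C(O)=C1c1ccc(O[Si](C)(C)C(C)(C)C)cc1 | intermediate
11 | (E)-but-2-en-1-ol (crotyl alcohol) | C/C=C/CO | starting material
12 | (2S,3S)-2,3-epoxybutan-1-ol | C[C@@H]1O[C@H]1CO | intermediate
13 | methyl bis(2,2,2-trifluoroethyl)phosphonoacetate | COC(=O)CP(=O)(OCC(F)(F)F)OCC(F)(F)F | starting material
14 | (2R,3S)-2,3-epoxybutanal | C[C@@H]1O[C@H]1C=O | intermediate
15 | methyl (2Z,4S,5S)-4,5-epoxyhex-2-enoate | C[C@@H]1O[C@H]1/C=C\C(=O)OC | intermediate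
16 | potassium (2Z,4S,5S)-4,5-epoxyhex-2-enoate | C[C@@H]1O[C@H]1/C=C\C(=O)[O-].[K+] | intermediate
17 | (2Z,4S,5S)-4,5-epoxyhex-2-enoyl chloride | C[C@@H]1O[C@H]1/C=C\C(=O)Cl | intermediate
18 | bis-TBS ether of the target diester | C[C@@H]1O[C@H]1/C=C\C(=O)OC1=C(c2ccc(O[Si](C)(C)C(C)(C)C)cc2)C(=O)C(OC(=O)/C=C\[C@@H]2O[C@H]2C)=C(c2ccc(O[Si](C)(C)C(C)(C)C)cc2)C1=O | intermediate
19 | CNP0407724.1, atromentin 2,5-bis[(2Z,4S,5S)-4,5-epoxyhex-2-enoate] | C[C@@H]1O[C@H]1/C=C\C(=O)OC1=C(c2ccc(O)cc2)C(=O)C(OC(=O)/C=C\[C@@H]2O[C@H]2C)=C(c2ccc(O)cc2)C1=O | target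

**Step count**
- Total step count: 9.
- Longest linear sequence: 6 steps (1, 2, 3, 4, 8, 9).
- The side chain (steps 5 to 7) is made in parallel.

**Steps most likely to fail**

**Step 4.**
- What may go wrong: aldol addition of the enolate to a not yet enolised 2-oxo group followed by lactonisation, chain growth instead of ring closure, or no acyl transfer at all.
- Fallback (known chemistry, cross-coupling on a preformed quinone instead of ring construction): it sets out from 2 and comes back at 10. Commercial 4-hydroxyphenylboronic acid pinacol ester is silylated with 2 (imidazole, DMF) to 4-(tert-butyldimethylsilyloxy)phenylboronic acid pinacol ester F1. Commercial bromanil and NaOMe in MeOH give 2,5-dibromo-3,6-dimethoxy-1,4-benzoquinone F2. A twofold Suzuki–Miyaura coupling of F1 with F2 (PdCl2(dppf), K3PO4, dioxane/H2O, 80 °C) gives 2,5-dimethoxy-3,6-bis[4-(tert-butyldimethylsilyloxy)phenyl]-1,4-benzoquinone F3. NaOH in aqueous MeOH hydrolyses the two vinylogous methyl esters by addition–elimination and also removes the aryl silyl groups, which gives atromentin F4 after acidification. Exhaustive silylation with 2 gives tetrakis-O-(tert-butyldimethylsilyl)atromentin F5. Its two vinylogous silyl esters are hydrolysed by AcOH/THF/H2O while the aryl silyl ethers stay, which returns 10.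

**Step 8.**
- What may go wrong: attack of the activated carboxyl group on the neighbouring epoxide, Z-to-E isomerisation or vinylketene formation during activation, and sluggish acylation of a weakly nucleophilic vinylogous carboxylate.
- Fallback (roles of the partners reversed): it sets out from 10 and 16 and comes back at 18. Compound 10 is converted with (COCl)2 and catalytic DMF in CH2Cl2 into 2,5-dichloro-3,6-bis[4-(tert-butyldimethylsilyloxy)phenyl]-1,4-benzoquinone F6, a vinylogous acid chloride. The unactivated carboxylate 16 (18-crown-6, MeCN, 0 °C to rt) then displaces both chlorides by addition–elimination, so the epoxy acid itself is never activated.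

**Step 9.**
- What may go wrong: acyl transfer from the activated enol esters to fluoride or to liberated phenol, and opening of the epoxides by HF.
- Fallback (deprotection moved ahead of acylation): it sets out from 10 and comes back at 19. Bu4NF in THF followed by acid frees atromentin F7 (the same compound as F4). Two equivalents of Bu4NOH deprotonate only the two strongly acidic enolic hydroxyls and give bis(tetrabutylammonium) atromentin-2,5-diolate F8. F8 is treated with 17 (made from 16 as in step 8) in CH2Cl2 at low temperature without further base. The anionic oxygens should be acylated and the neutral phenols should not, so 19 forms directly and no fluoride meets the diester.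

**Further compounds**
F1 | step 4 | 4-(tert-butyldimethylsilyloxy)phenylboronic acid pinacol ester | CC(C)(C)[Si](C)(C)Oc1ccc(B2OC(C)(C)C(C)(C)O2)cc1
F2 | step 4 | 2,5-dibromo-3,6-dimethoxy-1,4-benzoquinone | COC1=C(Br)C(=O)C(OC)=C(Br)C1=O
F3 | step 4 | 2,5-dimethoxy-3,6-bis[4-(tert-butyldimethylsilyloxy)phenyl]-1,4-benzoquinone | COC1=C(c2ccc(O[Si](C)(C)C(C)(C)C)cc2)C(=O)C(OC)=C(c2ccc(O[Si](C)(C)C(C)(C)C)cc2)C1=O
F4 | step 4 | atromentin | O=C1C(O)=C(c2ccc(O)cc2)C(=O)C(O)=C1c1ccc(O)cc1
F5 | step 4 | tetrakis-O-(tert-butyldimethylsilyl)atromentin | O=C1C(O[Si](C)(C)C(C)(C)C)=C(c2ccc(O[Si](C)(C)C(C)(C)C)cc2)C(=O)C(O[Si](C)(C)C(C)(C)C)=C1c1ccc(O[Si](C)(C)C(C)(C)C)cc1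
F6 | step 8 | 2,5-dichloro-3,6-bis[4-(tert-butyldimethylsilyloxy)phenyl]-1,4-benzoquinone | O=C1C(Cl)=C(c2ccc(O[Si](C)(C)C(C)(C)C)cc2)C(=O)C(Cl)=C1c1ccc(O[Si](C)(C)C(C)(C)C)cc1
F7 | step 9 | atromentin | O=C1C(O)=C(c2ccc(O)cc2)C(=O)C(O)=C1c1ccc(O)cc1
F8 | step 9 | bis(tetrabutylammonium) atromentin-2,5-diolate | [O-]C1=C(c2ccc(O)cc2)C(=O)C([O-])=C(c2ccc(O)cc2)C1=O.CCCC[N+](CCCC)(CCCC)CCCC.CCCC[N+](CCCC)(CCCC)CCCC
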